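**Plan**
- Retrosynthetic cuts: C12–C13 (alkyl–alkenyl coupling), C8=C17 (methylenation), C9–C10 (radical closure of ring B), C9=C11 (aldol condensation), C5–C6 (allylic substitution).
- Forward: ring A comes from 2,2-dimethylcyclohexanone; the C6–C8 chain is attached at C5 by copper-catalysed SN2′ alkylation; C9, C11 and C12 are added as a ketomalonate.
- Ring B: quaternary C10 carries the C20 methyl group and stands 1,5 to the C8 carbonyl, so a tertiary C10 radical made from the C10=C20 methylene group can add 6-exo to C9.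
- Change to the acceptor: C11 carries two esters during the closure (one is removed afterwards), so that C9 is the only β-carbon of the acceptor and 7-endo attack at C11 is blocked.
- Side chain: a (2E)-vinyl iodide with C15 (silyl ether) and C16 (isobutyrate) already differentiated is joined by Negishi coupling; C15 is oxidised to the acid last.
- Stereochemistry: C5 from the chiral copper catalyst; C10 and C9 relayed from C5 in the chair-like closure (C9 also under thermodynamic control next to C8=O); 13Z from syn-hydrostannation of butynediol and stereoretentive iodination and coupling.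

Key step: step 8

Assumption: labdane numbering is used throughout (ring A = C1–C5, C10; ring B = C5–C10; C20 = methyl on C10; C17 = methylene carbon on C8). The target is the ent-labdane (5R,9R,10R) with a 13Z alkene. Which antipode of the phosphoramidite ligand in step 4 gives the (1R) centre has to be fixed by a test run; both antipodes are available.

**Route**

Step 1
Reactants: 1 2,2-dimethylcyclohexan-1-one
Product: 2 2,2-dimethyl-6-methylidenecyclohexan-1-one
Conditions: (CH2O)n, PhNHMe·CF3CO2H, THF, reflux; crude enone used at once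
Reagents that add atoms: formaldehyde (as paraformaldehyde), C=O
Why: Mannich-type α-methylenation; only C6 of ketone 1 is enolisable, so iminium condensation and amine elimination can occur at one position only, and the dimerisation-prone enone is carried on directly.

Step 2
Reactants: 2 2,2-dimethyl-6-methylidenecyclohexan-1-one
Product: 3 6,6-dimethyl-2-methylidenecyclohexan-1-ol (racemic)
Conditions: NaBH4, CeCl3·7H2O, MeOH, −78 → 0 °C
Reagents that add atoms: none
Why: Luche reduction attacks the enone carbonyl 1,2 and leaves the exocyclic alkene; the racemic carbinol centre is destroyed in the next step.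

Step 3
Reactants: 3 6,6-dimethyl-2-methylidenecyclohexan-1-ol
Product: 4 1-(chloromethyl)-3,3-dimethylcyclohex-1-ene
Conditions: SOCl2, Et2O, 0 °C → rt
Reagents that add atoms: thionyl chloride, O=S(Cl)Cl
Why: Allylic chlorination with transposition (SNi′): the chlorosulfite delivers chloride to the unhindered exocyclic CH2 and not to the neopentyl-type carbinol carbon, which gives the primary chloride with the trisubstituted ring alkene.

Step 4
Reactants: 4 1-(chloromethyl)-3,3-dimethylcyclohex-1-ene; 5 2-(2-bromoethyl)-2-methyl-1,3-dioxolane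
Product: 7 2-{2-[(1R)-2,2-dimethyl-6-methylidenecyclohexyl]ethyl}-2-methyl-1,3-dioxolane, via Grignard reagent 6 (not isolated)
Conditions: 5, Mg, 2-MeTHF, 25 °C; then 4, copper thiophene-2-carboxylate Cu(O2CC4H3S) (3 mol %), O,O′-(1,1′-binaphthalene-2,2′-diyl) N,N-bis[1-(2-methoxyphenyl)ethyl]phosphoramidite (3.5 mol %), CH2Cl2, −78 °C, slow addition of 6
Reagents that add atoms: none
Why: Copper-catalysed asymmetric allylic alkylation (SN2′) of an endocyclic allylic chloride: the monovalent copper–phosphoramidite alkyl complex attacks ring carbon C5 anti to chloride, the alkene moves to the exocyclic C10=C20 position, and the ligand sets the C5 stereocentre.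

Step 5
Reactants: 7 2-{2-[(1R)-2,2-dimethyl-6-methylidenecyclohexyl]ethyl}-2-methyl-1,3-dioxolane
Product: 8 4-[(1R)-2,2-dimethyl-6-methylidenecyclohexyl]butan-2-one ((R)-γ-dihydroionone)
Conditions: PPTS, acetone/H2O, 50 °C
Reagents that add atoms: water, O
Why: Acid-catalysed ketal hydrolysis under buffered conditions mild enough to leave the exocyclic alkene in place; C5 is not epimerisable.

Step 6
Reactants: 8 (R)-γ-dihydroionone; 9 diethyl 2-oxopropanedioate (diethyl ketomalonate)
Product: 10 diethyl 2-{4-[(1R)-2,2-dimethyl-6-methylidenecyclohexyl]-2-oxobutyl}-2-hydroxypropanedioate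
Conditions: LiN(iPr)2, THF, −78 °C; 9, −78 °C; AcOH quench at −78 °C
Reagents that add atoms: none
Why: Kinetic deprotonation of the methyl ketone at the methyl group (future C9) and aldol addition to the very electrophilic, non-enolisable keto group of 9; the cold protic quench prevents retro-aldol cleavage.

Step 7
Reactants: 10 diethyl 2-{4-[(1R)-2,2-dimethyl-6-methylidenecyclohexyl]-2-oxobutyl}-2-hydroxypropanedioate
Product: 11 diethyl 2-{4-[(1R)-2,2-dimethyl-6-methylidenecyclohexyl]-2-oxobutylidene}propanedioate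
Conditions: MsCl, Et3N, CH2Cl2, 0 °C → rt
Reagents that add atoms: none
Why: Mesylation of the tertiary alcohol by way of sulfene and E1cB elimination through the C8 enolate give the alkylidene malonate, which has no E/Z issue because C11 carries two identical esters.

Step 8
Reactants: 11 diethyl 2-{4-[(1R)-2,2-dimethyl-6-methylidenecyclohexyl]-2-oxobutylidene}propanedioate
Product: 12 diethyl 2-[(1S,4aR,8aR)-5,5,8a-trimethyl-2-oxodecahydronaphthalen-1-yl]propanedioate (trans-fused; labdane numbering 5R,9S,10R)
Conditions: Fe(acac)3 (0.5 equiv), PhSiH3 (2.5 equiv), EtOH/(CH2OH)2 (5:1), 0.02 M, 60 °C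
Reagents that add atoms: none
Why: Trivalent iron and PhSiH3 in ethanol form an iron hydride that transfers a hydrogen atom to C20 of the 1,1-disubstituted alkene, so C20 becomes the methyl group and C10 a tertiary nucleophilic radical; this adds to C9, the β-carbon of the alkylidene malonate, and the malonyl radical is reduced by divalent iron and protonated by the solvent. The closest known reaction type is the iron-hydride reductive coupling of an unactivated alkene with an electron-poor alkene, run intramolecularly as a Giese cyclization. Ring B closes 6-exo-trig through a chair-like transition state. C10 is controlled by C5: with the C5 tether equatorial on the ring A chair, C9 reaches the radical from the face that carries H5, away from the axial C4 methyl group, so the new bond is equatorial, C20 ends axial and the fusion is trans. C9 should form with the malonate equatorial and, being α to the C8 ketone, can be equilibrated to that configuration with DBU if the axial epimer appears. The step needs hydrogen-atom transfer to the electron-rich alkene instead of hydride reduction of the acceptor, and attack at C9 instead of 7-endo attack at C11 or 5-exo attack at the C8 carbonyl carbon; the second ester makes C9 the only open β-position of a doubly activated alkene (C11 is fully substituted), and high dilution suppresses intermolecular addition.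

Step 9
Reactants: 12 diethyl 2-[(1S,4aR,8aR)-5,5,8a-trimethyl-2-oxodecahydronaphthalen-1-yl]propanedioate
Product: 13 ethyl 8-oxo-13,14,15,16,17-pentanor-ent-labdan-12-oate
Conditions: LiCl, H2O, DMSO, 150 °C
Reagents that add atoms: none
Why: Krapcho dealkoxycarbonylation removes the auxiliary ester, and under these conditions C9 can equilibrate through the C8 enol to the equatorial side chain.

Step 10
Reactants: 13 ethyl 8-oxo-13,14,15,16,17-pentanor-ent-labdan-12-oate
Product: 14 ethyl 13,14,15,16-tetranor-ent-labd-8(17)-en-12-oate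
Conditions: Ph3PCH3Br (3 equiv), KOtBu (2.8 equiv), toluene, 0 °C; then 13, 80 °C
Reagents that add atoms: methyltriphenylphosphonium bromide, C[P+](c1ccccc1)(c1ccccc1)c1ccccc1.[Br-]
Why: Wittig methylenation of the C8 ketone with preformed ylide and no excess alkoxide; the ylide does not attack the ester, and C9 is already in its stable equatorial configuration, so enolisation cannot lose it.

Step 11
Reactants: 14 ethyl 13,14,15,16-tetranor-ent-labd-8(17)-en-12-oate
Product: 15 13,14,15,16-tetranor-ent-labd-8(17)-en-12-ol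
Conditions: LiAlH4, THF, 0 °C
Reagents that add atoms: none
Why: Hydride reduction of the ester to the primary alcohol; the isolated 1,1-disubstituted alkene is inert to LiAlH4.

Step 12
Reactants: 15 13,14,15,16-tetranor-ent-labd-8(17)-en-12-ol
Product: 16 12-iodo-13,14,15,16-tetranor-ent-labd-8(17)-ene
Conditions: I2, PPh3, imidazole, CH2Cl2, 0 °C → rt
Reagents that add atoms: iodine, II
Why: Appel-type iodination of the unhindered primary alcohol by SN2 displacement of the alkoxyphosphonium ion.

Step 13
Reactants: 17 but-2-yne-1,4-diol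
Product: 18 (2E)-2-(tributylstannyl)but-2-ene-1,4-diol
Conditions: Bu3SnH, PdCl2(PPh3)2 (2 mol %), THF, rt
Reagents that add atoms: tributylstannane, CCCC[SnH](CCCC)CCCC
Why: Palladium-catalysed syn-hydrostannation of the symmetrical alkyne can give only one regioisomer and puts H and Sn cis, which fixes the two CH2O groups cis to each other (the later C15/C16 relationship).

Step 14
Reactants: 18 (2E)-2-(tributylstannyl)but-2-ene-1,4-diol
Product: 19 (2E)-4-[(tert-butyldimethylsilyl)oxy]-2-(tributylstannyl)but-2-en-1-ol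
Conditions: TBSCl (1.0 equiv), imidazole, CH2Cl2, −20 → 0 °C
Reagents that add atoms: tert-butyl(chloro)dimethylsilane, CC(C)(C)[Si](C)(C)Cl
Why: Selective silylation of the less hindered primary hydroxyl, the one on the CH= carbon and remote from the SnBu3 group (the later C15 oxygen).

Step 15
Reactants: 19 (2E)-4-[(tert-butyldimethylsilyl)oxy]-2-(tributylstannyl)but-2-en-1-ol
Product: 20 (2E)-4-[(tert-butyldimethylsilyl)oxy]-2-(tributylstannyl)but-2-en-1-yl 2-methylpropanoate
Conditions: i-PrCOCl, pyridine, DMAP (cat.), CH2Cl2, 0 °C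
Reagents that add atoms: 2-methylpropanoyl chloride, CC(C)C(Cl)=O
Why: Esterification (acyl chloride, nucleophilic catalysis) of the remaining hydroxyl, which becomes the C16 isobutyrate of the target.

Step 16
Reactants: 20 (2E)-4-[(tert-butyldimethylsilyl)oxy]-2-(tributylstannyl)but-2-en-1-yl 2-methylpropanoate
Product: 21 (2E)-4-[(tert-butyldimethylsilyl)oxy]-2-iodobut-2-en-1-yl 2-methylpropanoate
Conditions: I2, CH2Cl2, 0 °C
Reagents that add atoms: iodine, II
Why: Iododestannylation is an ipso substitution at the C–Sn bond and proceeds with retention of alkene geometry.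

Step 17
Reactants: 16 12-iodo-13,14,15,16-tetranor-ent-labd-8(17)-ene; 21 (2E)-4-[(tert-butyldimethylsilyl)oxy]-2-iodobut-2-en-1-yl 2-methylpropanoate
Product: 23 15-O-(tert-butyldimethylsilyl)-16-O-(2-methylpropanoyl)-ent-labda-8(17),13Z-diene-15,16-diol, via alkylzinc iodide 22 (not isolated)
Conditions: 16, Zn dust, LiCl, THF, 40 °C; then 21, PdCl2(dppf) (5 mol %), THF, rt
Reagents that add atoms: none
Why: Zinc insertion into the primary C–I bond followed by Negishi alkyl–alkenyl coupling; oxidative addition, transmetalation and reductive elimination keep the geometry of the vinyl iodide, which gives the 13Z alkene.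

Step 18
Reactants: 23 15-O-(tert-butyldimethylsilyl)-16-O-(2-methylpropanoyl)-ent-labda-8(17),13Z-diene-15,16-diol
Product: 24 16-(2-methylpropanoyloxy)-ent-labda-8(17),13Z-dien-15-ol
Conditions: HF·pyridine, pyridine, THF, 0 °C → rt
Reagents that add atoms: none
Why: Fluoride cleavage of the primary allylic silyl ether under buffered, weakly acidic conditions that leave the isobutyrate in place and do not promote acyl migration.

Step 19
Reactants: 24 16-(2-methylpropanoyloxy)-ent-labda-8(17),13Z-dien-15-ol
Product: 25 16-(2-methylpropanoyloxy)-ent-labda-8(17),13Z-dien-15-al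
Conditions: Dess–Martin periodinane, pyridine, CH2Cl2, 0 °C
Reagents that add atoms: none
Why: Dess–Martin oxidation of the allylic alcohol under buffered, non-isomerising conditions, so the 13Z geometry of the β,β-disubstituted enal should be kept.

Step 20
Reactants: 25 16-(2-methylpropanoyloxy)-ent-labda-8(17),13Z-dien-15-al
Product: 26 16-(2-methylpropanoyloxy)-ent-labda-8(17),13Z-dien-15-oic acid (target, CNP0269104.1)
Conditions: NaClO2, NaH2PO4, 2-methylbut-2-ene, t-BuOH/H2O, 0 °C → rt
Reagents that add atoms: sodium chlorite, [Na+].[O-]Cl=O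
Why: Pinnick oxidation with an alkene scavenger for hypochlorite converts the enal into the acid without touching the alkenes, the ester or the alkene geometry.

**Compound list**
1 | 2,2-dimethylcyclohexan-1-one | CC1(C)CCCCC1=O | starting material
2 | 2,2-dimethyl-6-methylidenecyclohexan-1-one | C=C1CCCC(C)(C)C1=O | intermediate
3 | 6,6-dimethyl-2-methylidenecyclohexan-1-ol (racemic) | C=C1CCCC(C)(C)C1O | intermediate
4 | 1-(chloromethyl)-3,3-dimethylcyclohex-1-ene | ClCC1=CC(C)(C)CCC1 | intermediate
5 | 2-(2-bromoethyl)-2-methyl-1,3-dioxolane | CC1(CCBr)OCCO1 | starting material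
6 | [2-(2-methyl-1,3-dioxolan-2-yl)ethyl]magnesium bromide | CC1(CC[Mg]Br)OCCO1 | intermediate
7 | 2-{2-[(1R)-2,2-dimethyl-6-methylidenecyclohexyl]ethyl}-2-methyl-1,3-dioxolane | C=C1CCCC(C)(C)[C@H]1CCC2(C)OCCO2 | intermediate
8 | 4-[(1R)-2,2-dimethyl-6-methylidenecyclohexyl]butan-2-one | C=C1CCCC(C)(C)[C@H]1CCC(C)=O | intermediate
9 | diethyl 2-oxopropanedioate | CCOC(=O)C(=O)C(=O)OCC | starting material
10 | diethyl 2-{4-[(1R)-2,2-dimethyl-6-methylidenecyclohexyl]-2-oxobutyl}-2-hydroxypropanedioate | C=C1CCCC(C)(C)[C@H]1CCC(=O)CC(O)(C(=O)OCC)C(=O)OCC | intermediate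
11 | diethyl 2-{4-[(1R)-2,2-dimethyl-6-methylidenecyclohexyl]-2-oxobutylidene}propanedioate | C=C1CCCC(C)(C)[C@H]1CCC(=O)C=C(C(=O)OCC)C(=O)OCC | intermediate
12 | diethyl 2-[(1S,4aR,8aR)-5,5,8a-trimethyl-2-oxodecahydronaphthalen-1-yl]propanedioate | O=C1CC[C@@H]2C(C)(C)CCC[C@@]2(C)[C@@H]1C(C(=O)OCC)C(=O)OCC | intermediate
13 | ethyl 2-[(1S,4aR,8aR)-5,5,8a-trimethyl-2-oxodecahydronaphthalen-1-yl]acetate | O=C1CC[C@@H]2C(C)(C)CCC[C@@]2(C)[C@@H]1CC(=O)OCC | intermediate
14 | ethyl 2-[(1R,4aR,8aR)-5,5,8a-trimethyl-2-methylidenedecahydronaphthalen-1-yl]acetate | C=C1CC[C@@H]2C(C)(C)CCC[C@@]2(C)[C@@H]1CC(=O)OCC | intermediate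
15 | 2-[(1R,4aR,8aR)-5,5,8a-trimethyl-2-methylidenedecahydronaphthalen-1-yl]ethan-1-ol | C=C1CC[C@@H]2C(C)(C)CCC[C@@]2(C)[C@@H]1CCO | intermediate
16 | (4aR,5R,8aR)-5-(2-iodoethyl)-1,1,4a-trimethyl-6-methylidenedecahydronaphthalene | C=C1CC[C@@H]2C(C)(C)CCC[C@@]2(C)[C@@H]1CCI | intermediate
17 | but-2-yne-1,4-diol | OCC#CCO | starting material
18 | (2E)-2-(tributylstannyl)but-2-ene-1,4-diol | OC/C(=C\CO)[Sn](CCCC)(CCCC)CCCC | intermediate
19 | (2E)-4-[(tert-butyldimethylsilyl)oxy]-2-(tributylstannyl)but-2-en-1-ol | OC/C(=C\CO[Si](C)(C)C(C)(C)C)[Sn](CCCC)(CCCC)CCCC | intermediate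
20 | (2E)-4-[(tert-butyldimethylsilyl)oxy]-2-(tributylstannyl)but-2-en-1-yl 2-methylpropanoate | CC(C)C(=O)OC/C(=C\CO[Si](C)(C)C(C)(C)C)[Sn](CCCC)(CCCC)CCCC | intermediate
21 | (2E)-4-[(tert-butyldimethylsilyl)oxy]-2-iodobut-2-en-1-yl 2-methylpropanoate | CC(C)C(=O)OC/C(I)=C\CO[Si](C)(C)C(C)(C)C | intermediate
22 | {2-[(1R,4aR,8aR)-5,5,8a-trimethyl-2-methylidenedecahydronaphthalen-1-yl]ethyl}zinc iodide | C=C1CC[C@@H]2C(C)(C)CCC[C@@]2(C)[C@@H]1CC[Zn]I | intermediate
23 | (2Z)-4-[(tert-butyldimethylsilyl)oxy]-2-{2-[(1R,4aR,8aR)-5,5,8a-trimethyl-2-methylidenedecahydronaphthalen-1-yl]ethyl}but-2-en-1-yl 2-methylpropanoate | C=C1CC[C@@H]2C(C)(C)CCC[C@@]2(C)[C@@H]1CC/C(=C/CO[Si](C)(C)C(C)(C)C)COC(=O)C(C)C | intermediate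
24 | (2Z)-4-hydroxy-2-{2-[(1R,4aR,8aR)-5,5,8a-trimethyl-2-methylidenedecahydronaphthalen-1-yl]ethyl}but-2-en-1-yl 2-methylpropanoate | C=C1CC[C@@H]2C(C)(C)CCC[C@@]2(C)[C@@H]1CC/C(=C/CO)COC(=O)C(C)C | intermediate
25 | (2Z)-4-oxo-2-{2-[(1R,4aR,8aR)-5,5,8a-trimethyl-2-methylidenedecahydronaphthalen-1-yl]ethyl}but-2-en-1-yl 2-methylpropanoate | C=C1CC[C@@H]2C(C)(C)CCC[C@@]2(C)[C@@H]1CC/C(=C/C=O)COC(=O)C(C)C | intermediate
26 | (2Z)-3-{[(2-methylpropanoyl)oxy]methyl}-5-[(1R,4aR,8aR)-5,5,8a-trimethyl-2-methylidenedecahydronaphthalen-1-yl]pent-2-enoic acid | C=C1CC[C@@H]2C(C)(C)CCC[C@@]2(C)[C@@H]1CC/C(=C/C(=O)O)COC(=O)C(C)C | target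

**Step count**
Total: 20 steps. Longest linear sequence: 16 steps (steps 1–12 and 17–20); steps 13–16 are the side branch to vinyl iodide 21.

**Steps most likely to fail**

1. Step 4. The copper alkyl may be too slow to attack the ring carbon next to the quaternary C4, so that substitution at the CH2Cl carbon (no stereocentre) takes over, or the enantioselectivity may be poor at this hindered position. The fallback is asymmetric conjugate addition followed by transposition of the oxygen function into the methylene group; it sets out from 5 (as Grignard reagent 6) and comes back at 7. Reagent 6 is added to commercial 4,4-dimethylcyclohex-2-en-1-one under CuBr·SMe2 and a Josiphos-type ferrocenyl diphosphine, and the magnesium enolate is trapped with formaldehyde to give (3S)-2-(hydroxymethyl)-4,4-dimethyl-3-[2-(2-methyl-1,3-dioxolan-2-yl)ethyl]cyclohexan-1-one F1. Mesylation and elimination (MsCl, Et3N) give (3R)-4,4-dimethyl-2-methylidene-3-[2-(2-methyl-1,3-dioxolan-2-yl)ethyl]cyclohexan-1-one F2. Luche reduction gives (3R)-4,4-dimethyl-2-methylidene-3-[2-(2-methyl-1,3-dioxolan-2-yl)ethyl]cyclohexan-1-ol F3, and methyl chloroformate with pyridine gives (3R)-4,4-dimethyl-2-methylidene-3-[2-(2-methyl-1,3-dioxolan-2-yl)ethyl]cyclohexyl methyl carbonate F4. Hydrogenolysis of the π-allyl palladium complex with formate (Pd(OAc)2, PBu3, HCO2NH4) should deliver hydride to the ring terminus and leave the exocyclic methylene, which gives 7.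

2. Step 8. The iron hydride may reduce the alkylidene malonate by conjugate hydride transfer before it transfers hydrogen to the alkene, or the C10 radical may be quenched before it closes. In the fallback the radical is made by halogen-atom abstraction when no hydride source is present; it sets out from 8 and comes back at 12. Cobalt-catalysed Markovnikov hydrochlorination of 8 (Co(BF4)2·6H2O, salicylaldimine ligand, TsCl, PhSiH3, t-BuOOH, EtOH), which passes through no carbocation and so leaves C5 untouched, gives 4-[(1R)-2-chloro-2,6,6-trimethylcyclohexyl]butan-2-one F5. Aldol addition to 9 as in step 6 gives diethyl 2-{4-[(1R)-2-chloro-2,6,6-trimethylcyclohexyl]-2-oxobutyl}-2-hydroxypropanedioate F6, and MsCl/Et3N gives diethyl 2-{4-[(1R)-2-chloro-2,6,6-trimethylcyclohexyl]-2-oxobutylidene}propanedioate F7. Slow addition of (Me3Si)3SiH and AIBN in toluene at 85 °C abstracts chlorine, and the same C10 radical closes to 12.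

3. Step 17. Zerovalent palladium may strip the allylic isobutyrate from 21 or 23 (ionisation or β-elimination of the acyloxy group), or the coupling may be slow enough for the alkylzinc to be protonated. In the fallback C15 and C16 are told apart by a lactone instead of by protecting groups; it sets out from 16 (as organozinc 22) and comes back at 25. Tetronic acid is converted with oxalyl bromide and DMF into 4-bromofuran-2(5H)-one F8, and Negishi coupling of 22 with F8 (PdCl2(dppf)) gives 4-{2-[(1R,4aR,8aR)-5,5,8a-trimethyl-2-methylidenedecahydronaphthalen-1-yl]ethyl}furan-2(5H)-one F9. AlMe3 and MeNHOMe·HCl open the lactone to (2Z)-4-hydroxy-N-methoxy-N-methyl-3-{2-[(1R,4aR,8aR)-5,5,8a-trimethyl-2-methylidenedecahydronaphthalen-1-yl]ethyl}but-2-enamide F10. This is acylated at once with 2-methylpropanoyl chloride and pyridine to (2Z)-4-[methoxy(methyl)amino]-4-oxo-2-{2-[(1R,4aR,8aR)-5,5,8a-trimethyl-2-methylidenedecahydronaphthalen-1-yl]ethyl}but-2-en-1-yl 2-methylpropanoate F11. Cp2Zr(H)Cl reduces the amide to aldehyde 25 in the presence of the ester.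

**Further compounds**
F1 | step 4 | (3S)-2-(hydroxymethyl)-4,4-dimethyl-3-[2-(2-methyl-1,3-dioxolan-2-yl)ethyl]cyclohexan-1-one | OCC1C(=O)CCC(C)(C)[C@H]1CCC2(C)OCCO2
F2 | step 4 | (3R)-4,4-dimethyl-2-methylidene-3-[2-(2-methyl-1,3-dioxolan-2-yl)ethyl]cyclohexan-1-one | C=C1C(=O)CCC(C)(C)[C@H]1CCC2(C)OCCO2
F3 | step 4 | (3R)-4,4-dimethyl-2-methylidene-3-[2-(2-methyl-1,3-dioxolan-2-yl)ethyl]cyclohexan-1-ol | C=C1C(O)CCC(C)(C)[C@H]1CCC2(C)OCCO2
F4 | step 4 | (3R)-4,4-dimethyl-2-methylidene-3-[2-(2-methyl-1,3-dioxolan-2-yl)ethyl]cyclohexyl methyl carbonate | C=C1C(OC(=O)OC)CCC(C)(C)[C@H]1CCC2(C)OCCO2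
F5 | step 8 | 4-[(1R)-2-chloro-2,6,6-trimethylcyclohexyl]butan-2-one | CC1(Cl)CCCC(C)(C)[C@H]1CCC(C)=O
F6 | step 8 | diethyl 2-{4-[(1R)-2-chloro-2,6,6-trimethylcyclohexyl]-2-oxobutyl}-2-hydroxypropanedioate | CC1(Cl)CCCC(C)(C)[C@H]1CCC(=O)CC(O)(C(=O)OCC)C(=O)OCC
F7 | step 8 | diethyl 2-{4-[(1R)-2-chloro-2,6,6-trimethylcyclohexyl]-2-oxobutylidene}propanedioate | CC1(Cl)CCCC(C)(C)[C@H]1CCC(=O)C=C(C(=O)OCC)C(=O)OCC
F8 | step 17 | 4-bromofuran-2(5H)-one | O=C1C=C(Br)CO1
F9 | step 17 | 4-{2-[(1R,4aR,8aR)-5,5,8a-trimethyl-2-methylidenedecahydronaphthalen-1-yl]ethyl}furan-2(5H)-one | C=C1CC[C@@H]2C(C)(C)CCC[C@@]2(C)[C@@H]1CCC3=CC(=O)OC3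
F10 | step 17 | (2Z)-4-hydroxy-N-methoxy-N-methyl-3-{2-[(1R,4aR,8aR)-5,5,8a-trimethyl-2-methylidenedecahydronaphthalen-1-yl]ethyl}but-2-enamide | C=C1CC[C@@H]2C(C)(C)CCC[C@@]2(C)[C@@H]1CC/C(=C/C(=O)N(C)OC)CO
F11 | step 17 | (2Z)-4-[methoxy(methyl)amino]-4-oxo-2-{2-[(1R,4aR,8aR)-5,5,8a-trimethyl-2-methylidenedecahydronaphthalen-1-yl]ethyl}but-2-en-1-yl 2-methylpropanoate | C=C1CC[C@@H]2C(C)(C)CCC[C@@]2(C)[C@@H]1CC/C(=C/C(=O)N(C)OC)COC(=O)C(C)C
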